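## Structural features

- The target is an isoflavan-quinone. A chroman (ring A fused to pyran ring C: O1, C2, C3, C4, C4a–C8a) carries at C3 a 2,3-dimethoxy-1,4-benzoquinone (ring B, C1'–C6'), with carbonyls at C2' and C5', methoxy groups at C3' and C4', and H at C6'.
- C3 is the only stereocentre and is (S) in the given SMILES. It bears H, ring B and the two methylene groups C2 (to O1) and C4 (to C4a), so there is no neighbouring centre to relay from.
- C3–H is allylic to C1'=C6' and vinylogously α to the C5' carbonyl. Base, and to a lesser degree acid or long heating, can tautomerise the alkylquinone to a quinone methide and erase the centre.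
- Ring A is a 1,2,3,4-tetraoxygenated benzene (O1 on C8a, OMe on C8, free OH on C7, OMe on C6). Ring B in its reduced form is the same kind of arene, so the two rings are near twins in oxidation potential.
- Fragile groups are the quinone (nucleophiles, base, reductants), the hindered C7 phenol, and the electron-rich ring A (oxidants, electrophiles).
- The real difficulty is not the chroman. It is to have ring B as a quinone with the correct C=O/OMe pattern while ring A stays an arene, and to deliver C3 intact next to that quinone.
- The key step exploits the C2'–C5' unit of ring B. The contiguous carbons C2'(=O), C3'(OMe), C4'(OMe), C5'(=O) are the carbon skeleton of dimethyl squarate, and C1'/C6' are a two-carbon alkyne unit. Ring B is therefore built, already oxidised, by strain-release ring expansion of a cyclobutenone and not by oxidation of an arene.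

## Logic of the disconnections

**18 ⇒ 17.** The O–CH2 bond of an acetal on the C7 oxygen is cut. The phenol must be masked from step 1 onward against base, organolithium and the ketene of the key step. The forward step must be a mild, base-free cleavage that leaves the quinone and C3 alone.

**17 ⇒ 14 (key).** The C1'–C2' bond of ring B is cut and C2' is reconnected to C5', which contracts the quinone to a four-membered ring carrying a carbinol and an alkyne. In one sentence: a 4-alkynyl-4-hydroxycyclobutenone that already carries the finished chroman is heated and ring-expands to the quinone. The gain is that ring B appears directly in the quinone oxidation state with both methoxy groups and the C6'–H in place, and no oxidant ever meets ring A. The demand is a clean thermal cascade through 15 and 16 that closes the six-membered ring and leaves C3 untouched.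

**14 ⇒ 11 + 12.** The C5'–C6' bond (carbinol carbon to alkyne carbon) is cut. 12 supplies C2'–C5' with both methoxy groups. 11 supplies C6' and C1' as a masked acetylide, together with the complete chroman and its stereocentre. The demand is mono-addition of 13 to one of the two equivalent carbonyls of 12 without metalation at C3.

**11 ⇒ 10 ⇒ 9 ⇒ 8.** C6' is removed (one-carbon homologation of an aldehyde), and C1' is traced back to a carboxyl carbon. The demand is that C3, now α to a carbonyl in 10, is not enolised.

**8 ⇒ 7.** The C3–H and C4–H bonds are cut. The stereocentre is set by hydrogenation of a trisubstituted olefin whose carboxyl group anchors the catalyst. The demand is high facial selectivity.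

**7 ⇒ 6 ⇒ 4 + 5.** O1–C2 and C3–C4 are cut. Ring C is formed by annulation of a salicylaldehyde with a C3 acceptor that also brings C1' as a nitrile carbon.

**4 ⇒ 3 ⇒ 2 ⇒ 1.** The C8a–O bond is cut back to C–Br and then C–H. Because 1 is symmetric, the two free ring positions are equivalent and only one substitution pattern can result.

## Other disconnections considered

**Alternative 1:** (the first that comes to mind) Cut O1–C2 and C3–C4, carrying ring B as a 2,3,4,5-tetramethoxyphenyl group. Forward: auxiliary-controlled benzylation gives imide A1, reduction and Mitsunobu closure give isoflavan A2, and oxidative demethylation with CAN makes the quinone last. Ground for rejection: in A2 both rings are tetraoxygenated arenes with para-disposed oxygens (C2'/C5' on ring B, C8a/C6 on ring A). Nothing in the structure tells the oxidant which ring to convert, and attack on ring A would open the pyran. The auxiliary also costs extra steps.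

**Alternative 2:** Cut the C3–H/C4–H bonds of an isoflav-3-ene. Forward: asymmetric hydrogenation of A3 (made from 4 and an arylacetic acid derivative) gives A2, followed by the same CAN oxidation. Ground for rejection: A3 has no coordinating group, so face selection rests on sterics alone against an ortho-methoxy aryl group. The route also ends in the same unselective ring oxidation as Alternative 1.

**Alternative 3:** Cut C3–C1' late. Forward: decarboxylative radical alkylation (Ag(I)/persulfate, Minisci-type) of quinone A4 with acid 8 gives A5. This is the shortest plan and reuses 8, but the C3 radical is planar and no element controls its face, so the configuration set by hydrogenation would be lost and A5 would be racemic. Persulfate is also a risk for ring A. The chosen plan keeps C3 a closed-shell sp3 carbon throughout.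

Key step: step 11

Assumption: the target is taken as the (3S) enantiomer as drawn; in step 6 the ligand antipode that delivers (R)-8 is used (both antipodes are available, the sense to be confirmed by correlation).

## Route

Step 1
Reactants: 1 syringaldehyde (4-hydroxy-3,5-dimethoxybenzaldehyde)
Product: 2 3,5-dimethoxy-4-(methoxymethoxy)benzaldehyde
Conditions: MOMCl, iPr2NEt, CH2Cl2, 0 °C → rt
Reagents that add atoms: chloromethyl methyl ether, COCCl
Why: O-alkylation of the acidic para-formyl phenol (MOM protection). MOM survives hydroxide, hydride, organolithium and heat, and leaves under mild acid at the end.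

Step 2
Reactants: 2 3,5-dimethoxy-4-(methoxymethoxy)benzaldehyde
Product: 3 2-bromo-3,5-dimethoxy-4-(methoxymethoxy)benzaldehyde
Conditions: NBS, MeCN, rt
Reagents that add atoms: N-bromosuccinimide, O=C1CCC(=O)N1Br
Why: Electrophilic aromatic bromination. The two free positions of 2 are equivalent by symmetry, each ortho to one OMe and para to the other, so only one monobromide can form.

Step 3
Reactants: 3 2-bromo-3,5-dimethoxy-4-(methoxymethoxy)benzaldehyde
Product: 4 2-hydroxy-3,5-dimethoxy-4-(methoxymethoxy)benzaldehyde
Conditions: Cu(acac)2 (5 mol %), N,N'-bis(4-hydroxy-2,6-dimethylphenyl)oxalamide (5 mol %), LiOH·H2O, DMSO/H2O, 80 °C; then aq. NaH2PO4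
Reagents that add atoms: lithium hydroxide, [Li+].[OH-]
Why: Copper-catalysed Ullmann-type hydroxylation of an aryl bromide, assisted by the ortho-formyl group. The product phenoxide is protected from further attack by its charge, and MOM is stable to hydroxide.

Step 4
Reactants: 4 2-hydroxy-3,5-dimethoxy-4-(methoxymethoxy)benzaldehyde; 5 acrylonitrile
Product: 6 6,8-dimethoxy-7-(methoxymethoxy)-2H-chromene-3-carbonitrile
Conditions: DABCO (0.5 equiv), neat 5 (excess), 80 °C
Reagents that add atoms: none
Why: DABCO-mediated Baylis–Hillman/oxa-Michael/dehydration annulation of a salicylaldehyde with acrylonitrile, the standard entry to 3-cyano-2H-chromenes. It forms O1–C2 and C3–C4 in one operation.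

Step 5
Reactants: 6 6,8-dimethoxy-7-(methoxymethoxy)-2H-chromene-3-carbonitrile
Product: 7 6,8-dimethoxy-7-(methoxymethoxy)-2H-chromene-3-carboxylic acid
Conditions: 10% aq. NaOH, reflux; then 1 M HCl to pH 3–4, 0 °C
Reagents that add atoms: sodium hydroxide, [Na+].[OH-]; water, O
Why: Alkaline hydrolysis of a conjugated nitrile to the carboxylate. The MOM acetal is inert to hydroxide, and cold, brief acidification should preserve it.

Step 6
Reactants: 7 6,8-dimethoxy-7-(methoxymethoxy)-2H-chromene-3-carboxylic acid
Product: 8 (3R)-6,8-dimethoxy-7-(methoxymethoxy)chromane-3-carboxylic acid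
Conditions: [Ir(cod)(SIPHOX)]BArF (1 mol %, antipode giving R), H2 (6 atm), Et3N (0.5 equiv), MeOH, 25 °C
Reagents that add atoms: none
Why: Carboxylate-directed iridium-catalysed asymmetric hydrogenation of a β-aryl-α-alkyl acrylic acid. The carboxylate binds iridium and the chiral spiro P,N pocket selects the olefin face, so C3 is set here. No group that homogeneous H2 would damage is present.

Step 7
Reactants: 8 (3R)-6,8-dimethoxy-7-(methoxymethoxy)chromane-3-carboxylic acid
Product: 9 [(3S)-6,8-dimethoxy-7-(methoxymethoxy)chroman-3-yl]methanol
Conditions: BH3·SMe2, THF, 0 °C → rt; then MeOH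
Reagents that add atoms: none
Why: Borane reduction of a carboxylic acid via the acyloxyborane, without enolisation. C3 is untouched, and the descriptor changes to S only through CIP priorities.

Step 8
Reactants: 9 [(3S)-6,8-dimethoxy-7-(methoxymethoxy)chroman-3-yl]methanol
Product: 10 (3R)-6,8-dimethoxy-7-(methoxymethoxy)chromane-3-carbaldehyde
Conditions: Dess–Martin periodinane, NaHCO3, CH2Cl2, 0 °C → rt; used crude at once
Reagents that add atoms: none
Why: Dess–Martin oxidation under buffered, non-basic conditions should give the α-branched aldehyde without enolisation or retro-oxa-Michael opening of the pyran.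

Step 9
Reactants: 10 (3R)-6,8-dimethoxy-7-(methoxymethoxy)chromane-3-carbaldehyde
Product: 11 (3S)-3-(2,2-dibromoethenyl)-6,8-dimethoxy-7-(methoxymethoxy)chromane
Conditions: CBr4, PPh3, CH2Cl2, 0 °C; then 2,6-lutidine, 10, −78 → 0 °C
Reagents that add atoms: carbon tetrabromide, BrC(Br)(Br)Br
Why: Ramirez dibromo-olefination (first stage of the Corey–Fuchs sequence) with the non-basic ylide Ph3P=CBr2. Lutidine buffers adventitious acid, so the MOM ether and the C3 centre should survive.

Step 10
Reactants: 11 (3S)-3-(2,2-dibromoethenyl)-6,8-dimethoxy-7-(methoxymethoxy)chromane; 12 dimethyl squarate (3,4-dimethoxycyclobut-3-ene-1,2-dione)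
Product: 14 4-{[(3S)-6,8-dimethoxy-7-(methoxymethoxy)chroman-3-yl]ethynyl}-4-hydroxy-2,3-dimethoxycyclobut-2-en-1-one (both carbinol epimers), via lithium acetylide 13 (not isolated)
Conditions: n-BuLi (2.05 equiv), THF, −78 °C; cannulate into 12, THF, −78 °C; sat. aq. NH4Cl, −78 °C
Reagents that add atoms: none
Why: Corey–Fuchs second stage: Br/Li exchange, α-elimination and 1,2-H shift (Fritsch–Buttenberg–Wiechell) give the alkyne, which the second equivalent of BuLi converts to acetylide 13. 1,2-Addition of 13 to one of the two equivalent carbonyls of 12 at −78 °C is a standard squarate reaction. The new carbinol centre forms without control, which does not matter because step 11 destroys it.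

Step 11
Reactants: 14 4-{[(3S)-6,8-dimethoxy-7-(methoxymethoxy)chroman-3-yl]ethynyl}-4-hydroxy-2,3-dimethoxycyclobut-2-en-1-one
Product: 17 5-[(3S)-6,8-dimethoxy-7-(methoxymethoxy)chroman-3-yl]-2,3-dimethoxy-1,4-benzoquinone, via enynylketene 15 (not isolated), via phenoxyl–aryl diradical 16 (not isolated)
Conditions: PhMe (0.01 M, degassed), 110 °C
Reagents that add atoms: none
Why: This is the Moore rearrangement, the known thermal ring expansion of squarate-derived 4-alkynyl-4-hydroxycyclobutenones to 2,3-dialkoxy-1,4-benzoquinones. Heating opens the strained four-membered ring of 14 by conrotatory 4π electrocyclic cleavage of the C(=O)–C(OH) bond; the donor hydroxyl rotates outward, so the alkynyl group turns inward and lies cis to the ketene in 15. The ketene carbon then bonds to the distal alkyne carbon (the one bearing the chroman) in a 6-endo-dig, Myers–Saito-like cycloaromatisation that closes the six-membered ring and gives diradical 16; transfer of the hydroxyl hydrogen to the σ-radical carbon gives quinone 17. Release of ring strain and the aromatic stabilisation of 16 drive the sequence, and since no oxidant, acid or base is present, ring A and the C3–H centre should remain spectators. No new stereocentre is formed: the carbinol centre of 14 is destroyed, so both epimers converge on 17, and C3 keeps the configuration set in step 6. The selectivity needed is six- over five-membered closure (5-exo-dig closure would give an alkylidenecyclopentenedione); an sp3 alkyl substituent on the alkyne terminus, as here, does not stabilise the exocyclic vinyl radical and so should favour the quinone. The regiochemistry is fixed by connectivity: the chroman-bearing carbon becomes C1' next to a carbonyl and the former acetylide carbon becomes C6'–H.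

Step 12
Reactants: 17 5-[(3S)-6,8-dimethoxy-7-(methoxymethoxy)chroman-3-yl]-2,3-dimethoxy-1,4-benzoquinone
Product: 18 5-[(3S)-7-hydroxy-6,8-dimethoxy-3,4-dihydro-2H-chromen-3-yl]-2,3-dimethoxycyclohexa-2,5-diene-1,4-dione (target)
Conditions: p-TsOH·H2O (0.2 equiv), MeOH, 40 °C
Reagents that add atoms: none
Why: Acid-catalysed acetal exchange (MOM cleavage) in methanol. Methanol traps the methoxymethyl cation as dimethoxymethane so it cannot alkylate C5 of ring A, any exchange at the quinone methoxy groups is degenerate in MeOH, and no base is present to epimerise C3.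

## Compound list

1 | syringaldehyde (4-hydroxy-3,5-dimethoxybenzaldehyde) | COc1cc(C=O)cc(OC)c1O | starting material
2 | 3,5-dimethoxy-4-(methoxymethoxy)benzaldehyde | COCOc1c(OC)cc(C=O)cc1OC | intermediate
3 | 2-bromo-3,5-dimethoxy-4-(methoxymethoxy)benzaldehyde | COCOc1c(OC)cc(C=O)c(Br)c1OC | intermediate
4 | 2-hydroxy-3,5-dimethoxy-4-(methoxymethoxy)benzaldehyde | COCOc1c(OC)cc(C=O)c(O)c1OC | intermediate
5 | acrylonitrile | C=CC#N | starting material
6 | 6,8-dimethoxy-7-(methoxymethoxy)-2H-chromene-3-carbonitrile | N#CC1=Cc2cc(OC)c(OCOC)c(OC)c2OC1 | intermediate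
7 | 6,8-dimethoxy-7-(methoxymethoxy)-2H-chromene-3-carboxylic acid | OC(=O)C1=Cc2cc(OC)c(OCOC)c(OC)c2OC1 | intermediate
8 | (3R)-6,8-dimethoxy-7-(methoxymethoxy)chromane-3-carboxylic acid | OC(=O)[C@H]1COc2c(cc(OC)c(OCOC)c2OC)C1 | intermediate
9 | [(3S)-6,8-dimethoxy-7-(methoxymethoxy)chroman-3-yl]methanol | OC[C@H]1COc2c(cc(OC)c(OCOC)c2OC)C1 | intermediate
10 | (3R)-6,8-dimethoxy-7-(methoxymethoxy)chromane-3-carbaldehyde | O=C[C@H]1COc2c(cc(OC)c(OCOC)c2OC)C1 | intermediate
11 | (3S)-3-(2,2-dibromoethenyl)-6,8-dimethoxy-7-(methoxymethoxy)chromane | BrC(Br)=C[C@H]1COc2c(cc(OC)c(OCOC)c2OC)C1 | intermediate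
12 | dimethyl squarate (3,4-dimethoxycyclobut-3-ene-1,2-dione) | COC1=C(OC)C(=O)C1=O | starting material
13 | lithium {[(3S)-6,8-dimethoxy-7-(methoxymethoxy)chroman-3-yl]ethynyl}ide | [Li]C#C[C@H]1COc2c(cc(OC)c(OCOC)c2OC)C1 | intermediate (not isolated)
14 | 4-{[(3S)-6,8-dimethoxy-7-(methoxymethoxy)chroman-3-yl]ethynyl}-4-hydroxy-2,3-dimethoxycyclobut-2-en-1-one (both carbinol epimers) | COC1=C(OC)C(O)(C#C[C@H]2COc3c(cc(OC)c(OCOC)c3OC)C2)C1=O | intermediate
15 | (Z)-enynylketene: (3Z)-4-hydroxy-2,3-dimethoxy-6-[(3S)-6,8-dimethoxy-7-(methoxymethoxy)chroman-3-yl]hexa-1,3-dien-5-yn-1-one | O=C=C(OC)/C(OC)=C(\C#C[C@H]1COc2c(cc(OC)c(OCOC)c2OC)C1)O | intermediate (not isolated)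
16 | phenoxyl–aryl σ-diradical (4-hydroxy-2,3-dimethoxy-6-[(3S)-chroman-3-yl]phenoxyl with the radical at C5) | [O]c1c(OC)c(OC)c(O)[c]c1[C@H]2COc3c(cc(OC)c(OCOC)c3OC)C2 | intermediate (not isolated)
17 | 5-[(3S)-6,8-dimethoxy-7-(methoxymethoxy)chroman-3-yl]-2,3-dimethoxy-1,4-benzoquinone | COC1=C(OC)C(=O)C([C@H]2COc3c(cc(OC)c(OCOC)c3OC)C2)=CC1=O | intermediate
18 | 5-[(3S)-7-hydroxy-6,8-dimethoxy-3,4-dihydro-2H-chromen-3-yl]-2,3-dimethoxycyclohexa-2,5-diene-1,4-dione | COC1=C(OC)C(=O)C([C@H]2COc3c(cc(OC)c(O)c3OC)C2)=CC1=O | target

## Step count and least certain steps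

Total step count: 12. Longest linear sequence: 12 steps (from 1; 5 and 12 are purchased).

**Step 11 (key step).** The enynylketene may close to the five-membered ring, the σ-radical may abstract hydrogen from the chroman C2/C4 positions, or C3 may erode thermally, because the diradical is indiscriminate and the product is an epimerisable alkylquinone. Fallback through a closed-shell manifold, setting out from 10: Takai olefination (CrCl2, CHI3, THF) gives (3S)-3-[(E)-2-iodoethenyl]-6,8-dimethoxy-7-(methoxymethoxy)chromane F1. Iodine–lithium exchange (t-BuLi, −78 °C) and addition to 12 give the 4-alkenyl-4-hydroxycyclobutenone F2. Heating in toluene opens the ring and the dienylketene closes by 6π-electrocyclisation, with no diradical, to the hydroquinone F3. Mild oxidation with Ag2O (or air), which should not touch the protected ring A, returns to the route at 17.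

**Step 3.** C–O coupling may be slow at the di-ortho-substituted bromide, leaving the aldehyde open to disproportionation or hydrodebromination in warm hydroxide. Fallback setting out from 3: Miyaura borylation (B2pin2, Pd/SPhos, KOAc, dioxane) gives the pinacol boronate F4, and oxidation with N-methylmorpholine N-oxide (no peroxide, hence no Dakin cleavage of the salicylaldehyde) returns to 4.

**Step 6.** Facial selectivity may be insufficient on this electron-rich, heavily oxygenated substrate, since the ligand pocket was optimised on simpler cinnamic acids. Fallback setting out from 7: hydrogenation over Pd/C gives the racemic acid F5. Crystallisation with 1-phenylethylamine, used as whichever enantiomer forms the less soluble salt with the (R)-acid, should give that salt, F6. Acidification releases 8.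

**Step 10.** Excess butyllithium may metalate the propargylic C3–H (allenyl anion, erosion of configuration), or the carbenoid rearrangement may be incomplete, followed by double addition to 12. Fallback setting out from 10: Seyferth–Gilbert homologation with the Ohira–Bestmann reagent (K2CO3, MeOH) gives the terminal alkyne (3S)-3-ethynyl-6,8-dimethoxy-7-(methoxymethoxy)chromane F7. Deprotonation with EtMgBr (1.0 equiv), which cannot touch C3–H, and addition of the magnesium acetylide to 12 return to 14.

**Step 12.** The acid may promote conjugate addition to the quinone or tautomerisation toward the quinone methide (epimerisation at C3) during acetal cleavage. Fallback setting out from 17: reduction with Na2S2O4 gives the hydroquinone F3, in which C3–H is no longer activated and there is no acceptor. The MOM group is removed there (HCl, MeOH) to give the triol 5-[(3S)-7-hydroxy-6,8-dimethoxychroman-3-yl]-2,3-dimethoxybenzene-1,4-diol F8. Selective reoxidation of the hydroquinone ring with Ag2O (or air) arrives at 18.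

## Further compounds

F1 | step 11 | (3S)-3-[(E)-2-iodoethenyl]-6,8-dimethoxy-7-(methoxymethoxy)chromane | I/C=C/[C@H]1COc2c(cc(OC)c(OCOC)c2OC)C1
F2 | step 11 | 4-{(E)-2-[(3S)-6,8-dimethoxy-7-(methoxymethoxy)chroman-3-yl]ethenyl}-4-hydroxy-2,3-dimethoxycyclobut-2-en-1-one (both carbinol epimers) | COC1=C(OC)C(O)(/C=C/[C@H]2COc3c(cc(OC)c(OCOC)c3OC)C2)C1=O
F3 | step 11 | 5-[(3S)-6,8-dimethoxy-7-(methoxymethoxy)chroman-3-yl]-2,3-dimethoxybenzene-1,4-diol | COc1c(OC)c(O)c([C@H]2COc3c(cc(OC)c(OCOC)c3OC)C2)cc1O
F4 | step 3 | 3,5-dimethoxy-4-(methoxymethoxy)-2-(4,4,5,5-tetramethyl-1,3,2-dioxaborolan-2-yl)benzaldehyde | COCOc1c(OC)cc(C=O)c(B2OC(C)(C)C(C)(C)O2)c1OC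
F5 | step 6 | rac-6,8-dimethoxy-7-(methoxymethoxy)chromane-3-carboxylic acid | OC(=O)C1COc2c(cc(OC)c(OCOC)c2OC)C1
F6 | step 6 | 1-phenylethylammonium (3R)-6,8-dimethoxy-7-(methoxymethoxy)chromane-3-carboxylate (the structure does not show the hand of the amine) | CC([NH3+])c1ccccc1.[O-]C(=O)[C@H]1COc2c(cc(OC)c(OCOC)c2OC)C1
F7 | step 10 | (3S)-3-ethynyl-6,8-dimethoxy-7-(methoxymethoxy)chromane | C#C[C@H]1COc2c(cc(OC)c(OCOC)c2OC)C1
F8 | step 12 | 5-[(3S)-7-hydroxy-6,8-dimethoxychroman-3-yl]-2,3-dimethoxybenzene-1,4-diol | COc1c(OC)c(O)c([C@H]2COc3c(cc(OC)c(O)c3OC)C2)cc1O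
A1 | alternative 1 | (4S)-4-benzyl-3-{(2S)-3-[2-(benzyloxy)-3,5-dimethoxy-4-(methoxymethoxy)phenyl]-2-(2,3,4,5-tetramethoxyphenyl)propanoyl}oxazolidin-2-one | COc1cc([C@H](Cc2cc(OC)c(OCOC)c(OC)c2OCc3ccccc3)C(=O)N4C(=O)OC[C@@H]4Cc5ccccc5)c(OC)c(OC)c1OC
A2 | alternative 1 | (3S)-6,8-dimethoxy-7-(methoxymethoxy)-3-(2,3,4,5-tetramethoxyphenyl)chromane | COc1cc([C@H]2COc3c(cc(OC)c(OCOC)c3OC)C2)c(OC)c(OC)c1OC
A3 | alternative 2 | 6,8-dimethoxy-7-(methoxymethoxy)-3-(2,3,4,5-tetramethoxyphenyl)-2H-chromene | COc1cc(C2=Cc3cc(OC)c(OCOC)c(OC)c3OC2)c(OC)c(OC)c1OC
A4 | alternative 3 | 2,3-dimethoxy-1,4-benzoquinone | COC1=C(OC)C(=O)C=CC1=O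
A5 | alternative 3 | rac-5-[6,8-dimethoxy-7-(methoxymethoxy)chroman-3-yl]-2,3-dimethoxy-1,4-benzoquinone | COC1=C(OC)C(=O)C(C2COc3c(cc(OC)c(OCOC)c3OC)C2)=CC1=O
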